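Picture a one-step world: substrate turns into other capture product on one fixed constant, and the moment of addition hardly counts. Test that against the violet run.

the same everywhere: first nucleophile 100 mM

| charge | substrate | second nucleophile | remark | time |
|---|---|---|---|---|
| violet | 20 mM | 16 mM | run made earlier |  |
| teal | 30 mM | 16 mM | run made earlier |  |
| Friday's | 20 mM | 16.0 mM (in portions, 4, over 3.0 h) | first portion at the start, last at 3.0 h | 5.0 h |
| Saturday's | 20 mM | 16.0 mM (fed, over 3.0 h) | all else is in the flask from the start; the feed brings no volume worth counting | 5.0 h |
| Thursday's | 20 mM | 16.0 mM | everything together at the start | 5.0 h |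
| Monday's | 20 mM (fed, over 3.0 h) | 16.0 mM | all else is in the flask from the start; the feed brings no volume worth counting | 5.0 h |
| Sunday's | 20 mM | 16.0 mM (fed, over 50 min) | all else is in the flask from the start; the feed brings no volume worth counting | 5.0 h |

violet run (percent of the substrate charged)

| time / h | other capture product / % | target / % |
|---|---|---|
| 0.417 | 9.1 | 4.9 |
| 1.33 | 23.9 | 8.2 |
| 2.50 | 36.1 | 9.6 |
| 4.00 | 45.5 | 10.4 |
| 5.00 | 50.0 | 11.2 |

teal run (percent of the substrate charged)

| time / min | other capture product / % | target / % |
|---|---|---|
| 2.50 | 1.2 | 1.2 |
| 5.00 | 2.2 | 1.3 |
| 8.00 | 3.5 | 1.9 |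
| 15.0 | 5.7 | 3.3 |
| 30.0 | 10.6 | 4.9 |

(scatter of a reading: 0.3 percentage points)

* which flask leads in amount of other capture product, in percent of the substrate charged ("all alike" within 1.5 percentage points) (Friday's / Saturday's / Thursday's / Monday's / Sunday's / all alike)
* how much other capture product is there at the end, in percent of the substrate charged: Friday's
* how much other capture product is there at the end, in percent of the substrate charged: Saturday's
* how much other capture product is there at the end, in percent of the substrate charged: Thursday's
* how much other capture product is there at the end, in percent of the substrate charged: Monday's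
* how much other capture product is there at the end, in percent of the substrate charged: Sunday's



Read violet's pseudo-first-order constant, the rate of other capture product per unit of substrate left. It is 0.235 h⁻¹ up to the first reading and 0.119 h⁻¹ over the last window. Now charge one second nucleophile per capture: violet's average amount left drops from 15.1 mM to 7.39 mM, so both fall to about half.

So count time in the flask. Carry the mean stay, the end time less the average moment at which the fed reagent goes in, for Saturday's 3.50 h. Friday's portions average the same moment, and Monday's substrate has the same stay. Sunday's stay is 4.58 h, and Thursday's is the full 5.0 h, so expect Thursday's to lead at violet's 50.0%. Read violet between readings at the mean stay: Saturday's should hold 42.4%.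

The forecast differs: 51% for Friday's, 51.5% for Saturday's, 50% for Thursday's, 42% for Monday's, 51% for Sunday's, with Saturday's ahead, on the grounds “Feeding the second nucleophile therefore hardly changes target”.

The flasks give 41.0% for Friday's, 41.2% for Saturday's, 44.3% for Monday's, 47.9% for Sunday's, and 50.2% for Thursday's, which leads.

    substrate ⇌ intermediate (K = 0.00550, k = 0.0320 min⁻¹)
    first nucleophile + intermediate → target (k = 9.30 M⁻¹ min⁻¹)
    second nucleophile + intermediate → other capture product (k = 60.0 M⁻¹ min⁻¹)
    second nucleophile + target → over-reaction product (k = 0.0820 M⁻¹ min⁻¹)
    first nucleophile ⇌ dormant form (K = 0.460, k = 0.0320 min⁻¹)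
    2 first nucleophile → homo dimer (k = 0.430 M⁻¹ min⁻¹)

In Friday's, substrate and intermediate relax by their interconversion alone with a half-life of 0.118 min, while at 0.229 h capture by second nucleophile takes intermediate with a half-life of 0.052 h, which is 26.4 times longer. In Friday's at 5.00 h, intermediate stands at 0.221% against substrate at 43.6%. Sunday's stay of 4.58 h reads violet at 48.1%, and Sunday's flask gives 47.9%.

The data come from a simulation on assumed constants, noise included.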